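**Retrosynthetic overview**
1. Cut the C6(pyranone)–C1′(chain) bond. This gives C6-zincated 2-methoxy-3,5-dimethyl-4-pyranone and (S)-11-iodoundecan-2-yl acetate. The zinc species is an α-alkoxyvinyl/β-acylvinyl carbanion, the masked acyl anion of the triketide δ-carbonyl, so both carbons joined are innately electrophilic.
2. The iodide comes from the chloride by halide exchange. The chloride comes from 8-chlorooctyl Grignard plus (S)-propylene oxide, with the alkoxide acetylated in the same flask. The stereocentre is bought.
3. The 6-H pyranone comes from regioselective O-methylation of 4-hydroxy-3,5-dimethyl-2-pyranone. That comes from γ-formylation and lactonisation of methyl 2-methyl-3-oxopentanoate.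
4. Ring order: the only ring, the pyranone, is closed first (step 1), and the chain is attached last.

Assumption: the single stereocentre reads as (S) from the SMILES, and commercial (S)-propylene oxide of at least 99% ee sets the enantiopurity.

**Step 1**
Reactants: 1 methyl 2-methyl-3-oxopentanoate (racemic); 2 methyl formate
Product: 5 4-hydroxy-3,5-dimethyl-2H-pyran-2-one, via dilithio dianion 3 (not isolated), via formyl keto ester 4 (not isolated)
Conditions: LiN(iPr)2 (LDA, commercial solution, 2.1 equiv), THF, −78 → 0 °C; 2 (0.5 equiv), −78 → 0 °C; 2 M HCl; crude, DBU (1.0 equiv), toluene, 80 °C; 1 M HCl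
Reagents that add atoms: none
Why: The γ-carbon of the β-keto ester dianion is its most nucleophilic site, so crossed Claisen-type C-formylation gives 4 (the second equivalent of dianion absorbs the acidic product proton), and the formyl enol of 4 lactonises onto the ester under DBU (dianion acylation, then pyranone lactonisation); C2 and C4 both become sp2, so no stereocentre remains.

**Step 2**
Reactants: 5 4-hydroxy-3,5-dimethyl-2H-pyran-2-one
Product: 7 2-methoxy-3,5-dimethyl-4H-pyran-4-one, via hydroxypyrylium triflate 6 (not isolated)
Conditions: MeOTf (1.3 equiv), CH2Cl2, 0 °C → rt; sat. aq. NaHCO3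
Reagents that add atoms: methyl trifluoromethanesulfonate, COS(=O)(=O)C(F)(F)F
Why: Under neutral conditions the hard methylating agent attacks the most basic oxygen, the lactone carbonyl, to give 6, which loses the 4-OH proton on work-up and leaves the α-methoxy-γ-pyranone rather than the 4-methoxy-2-pyranone (regiospecific O-alkylation of an ambident vinylogous acid).

**Step 3**
Reactants: 8 1-bromo-8-chlorooctane; 9 (S)-2-methyloxirane ((S)-propylene oxide)
Product: 12 (S)-11-chloroundecan-2-yl acetate, via 8-chlorooctylmagnesium bromide 10 (not isolated), via bromomagnesium alkoxide 11 (not isolated)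
Conditions: Mg (1.1 equiv), cat. I2, THF, 40 °C; CuI (10 mol %), −30 °C; 9 (1.1 equiv), −30 → 0 °C; Ac2O (2 equiv), DMAP (5 mol %), 0 °C → rt
Reagents that add atoms: acetic anhydride, CC(=O)OC(C)=O
Why: Magnesium inserts only into the C–Br bond, the CuI-catalysed Grignard opens the epoxide by SN2 attack at the unsubstituted carbon so the C–O stereocentre of 9 is carried over untouched as (S), and the alkoxide is acetylated in the same flask (copper-catalysed epoxide opening, then O-acylation).

**Step 4**
Reactants: 12 (S)-11-chloroundecan-2-yl acetate
Product: 13 (S)-11-iodoundecan-2-yl acetate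
Conditions: NaI (5 equiv), 2-butanone, 80 °C, 24 h
Reagents that add atoms: sodium iodide, [Na+].[I-]
Why: Finkelstein halide exchange at the primary carbon is driven by precipitation of NaCl and touches neither the acetate nor the remote stereocentre.

**Step 5 (key step)**
Reactants: 7 2-methoxy-3,5-dimethyl-4H-pyran-4-one; 13 (S)-11-iodoundecan-2-yl acetate
Product: 15 (S)-11-(6-methoxy-3,5-dimethyl-4-oxo-4H-pyran-2-yl)undecan-2-yl acetate (target), via pyranonylzinc chloride 14 (not isolated)
Conditions: 7 (1.5 equiv), TMPZnCl·LiCl (1.4 equiv; TMP = 2,2,6,6-tetramethylpiperidin-1-yl), THF, 25 °C, 2 h; then 13 (1.0 equiv), Ni(acac)2 (10 mol %), 4-fluorostyrene (20 mol %), THF/NMP 2:1, −15 → 25 °C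
Reagents that add atoms: none
Why: Proposed new method: the only ring C–H of 7 sits on the enol-ether carbon next to the ring oxygen and is removed by the hindered zinc amide as the C2–H of chromones is, giving 14, an α-alkoxyvinyl (masked acyl) and β-acylvinyl carbanion at the carbon that is normally the electrophilic end of the vinylogous ester; this soft zinc reagent ignores the acetate, and Ni(acac)2/4-fluorostyrene couples it with the primary C–I carbon of 13 (alkyl-radical oxidative addition, transmetalation, styrene-accelerated reductive elimination ahead of β-hydride loss) without touching the remote (S) centre; the closest known reaction types are TMP-zinc C–H metalation of chromones followed by Negishi coupling, and Ni-catalysed Negishi coupling of arylzinc halides with primary alkyl iodides.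

**Compound list**
1 | methyl 2-methyl-3-oxopentanoate (racemic) | CCC(=O)C(C)C(=O)OC | starting material
2 | methyl formate | COC=O | starting material
3 | dilithium bis-enolate (dianion) of methyl 2-methyl-3-oxopentanoate | [Li+].[Li+].CC=C([O-])C(C)=C([O-])OC | intermediate
4 | methyl 2,4-dimethyl-3,5-dioxopentanoate (stereoisomer/enol mixture) | COC(=O)C(C)C(=O)C(C)C=O | intermediate
5 | 4-hydroxy-3,5-dimethyl-2H-pyran-2-one | Cc1coc(=O)c(C)c1O | intermediate
6 | 4-hydroxy-2-methoxy-3,5-dimethylpyrylium trifluoromethanesulfonate | COc1[o+]cc(C)c(O)c1C.[O-]S(=O)(=O)C(F)(F)F | intermediate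
7 | 2-methoxy-3,5-dimethyl-4H-pyran-4-one | COc1occ(C)c(=O)c1C | intermediate
8 | 1-bromo-8-chlorooctane | ClCCCCCCCCBr | starting material
9 | (S)-2-methyloxirane | C[C@H]1CO1 | starting material
10 | 8-chlorooctylmagnesium bromide | ClCCCCCCCC[Mg]Br | intermediate
11 | bromomagnesium (S)-11-chloroundecan-2-olate | ClCCCCCCCCC[C@H](C)O[Mg]Br | intermediate
12 | (S)-11-chloroundecan-2-yl acetate | ClCCCCCCCCC[C@H](C)OC(C)=O | intermediate
13 | (S)-11-iodoundecan-2-yl acetate | ICCCCCCCCC[C@H](C)OC(C)=O | intermediate
14 | (6-methoxy-3,5-dimethyl-4-oxo-4H-pyran-2-yl)zinc chloride, LiCl complex | COc1oc([Zn]Cl)c(C)c(=O)c1C.[Li+].[Cl-] | intermediate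
15 | (S)-11-(6-methoxy-3,5-dimethyl-4-oxo-4H-pyran-2-yl)undecan-2-yl acetate | COc1oc(CCCCCCCCC[C@H](C)OC(C)=O)c(C)c(=O)c1C | target

**Totals**
Total step count: 5.
Longest linear sequence: 3 (steps 1, 2, 5 or steps 3, 4, 5).

**Three steps most likely to fail**

Step 5. The electron-poor, ortho-methylated zinc reagent 14 may transmetalate too slowly to nickel, so that 13 is lost to reduction or elimination. The fallback sets out from 7. It is zincated to 14 as before, and 14 is quenched with I2 to give isolable 2-iodo-6-methoxy-3,5-dimethyl-4H-pyran-4-one F1. F1 and 13 are then joined by reductive cross-electrophile coupling (NiI2 10 mol %, 4,4′-di-tert-butyl-2,2′-bipyridine, Zn dust, NaI, pyridine, DMPU, 60 °C). Here the activated C6–I bond adds to low-valent nickel and the alkyl iodide enters as a radical, so no transmetalation is needed. This fallback comes back to the route at 15.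

Step 1. Formylation of the dianion can stall through proton transfer, or give O-formyl and polymeric material. The fallback sets out from 1, which is heated neat at 100 °C with tert-butoxybis(dimethylamino)methane. Only the C4 methylene can condense, because C2 carries a single hydrogen. The product is methyl (E)-5-(dimethylamino)-2,4-dimethyl-3-oxopent-4-enoate F2. Hydrolysis with 2 M HCl/THF unmasks the formyl group and comes back to the route at 4, which is lactonised with DBU as in step 1.

Step 2. Methylation may leak to the 4-methoxy-2-pyranone isomer. The fallback sets out from 4, taken crude before the DBU treatment, and removes the regiochemical question by cyclodehydration with PPh3/CCl4 in THF at rt. The formyl enol is activated as its oxyphosphonium salt and the ester carbonyl oxygen closes the six-membered ring. The methoxy group of the ester therefore becomes the C2 methoxy group directly. This bypasses 5 and 6 and comes back to the route at 7. New compounds outside the list: none F0.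

**Further compounds**
F1 | step 5 | 2-iodo-6-methoxy-3,5-dimethyl-4H-pyran-4-one | COc1oc(I)c(C)c(=O)c1C
F2 | step 1 | methyl (E)-5-(dimethylamino)-2,4-dimethyl-3-oxopent-4-enoate | COC(=O)C(C)C(=O)/C(C)=C/N(C)C
F0 | step 2 | none | none
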